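## Analysis of the target

The target 19 is a trans-fused decalin (ring A = C1–C5 and C10, ring B = C5–C10, drimane numbering, C11 being the CH2 on C9; intermediates without C11 are named as 11-nordrimanes). It carries a C3 ketone beside the C4 gem-dimethyl group, a trisubstituted C7=C8 alkene with the C8 methyl group, an angular methyl group on the quaternary C10 and, through C11–O, a 7-coumarinyl ether. The three stereocentres C5, C9 and C10 are contiguous (5S,9S,10R). With β defined as the face of the C10 methyl group, H5 is α (trans fusion) and C11 is also α, so the side chain on C9 is axial and anti to the angular methyl group, the less stable arrangement at C9. The coumarin lactone does not tolerate hydroxide, hydride or organometallic reagents, H9 is allylic, and the C7=C8 alkene can migrate under strong acid, so the aryl ether must come late and the closing steps must be mild. The difficulties are the absolute configuration of the quaternary C10, the trans relation of H5 to it next to the bulky C4, and the axial C9–C11 bond, which equilibration or hydrogen delivery to the open α-face of C9 would both set the wrong way. The plan rests on the match between ring B (C5–C10 with methyl groups on C8 and C10, the C7=C8 unsaturation and an oxygen on C9) and 2,6-dimethyl-1,4-benzoquinone 3, whose second alkene, C5=C10, can take up C1–C4 of ring A, with the C3 oxygen and both C4 methyl groups, as a silyloxy diene.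

## Retrosynthetic reasoning

**19 ⇒ 18.** The C3 ketone is unmasked last from the C2=C3 silyl enol ether of 18. This enol ether is the one the cycloaddition creates; it is shielded by C4 and by the silyl group, so it can serve as the ketone protecting group through every basic and nucleophilic step. No separate protection and deprotection pair is needed, and the final desilylation is mild enough for the lactone and the C7=C8 alkene.

**18 ⇒ 16 + 17.** The C11–O(aryl) bond is cut to give the primary alcohol 16 and umbelliferone 17. This keeps the lactone out of all strongly basic steps and makes the end convergent. The forward reaction is a redox condensation at a primary carbinol that touches no stereocentre.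

**16 ⇒ 14 ⇒ 13.** The C9–C11 bond is cut. A homoallylic alcohol with a C7=C8 alkene is the product pattern of a [2,3]-Wittig shift of the C7 allylic ether 14, made from the 7α-alcohol 13. The shift is suprafacial, so an α-oxygen on C7 places C11 on the α-face of C9 and moves the alkene from C8=C9 to C7=C8 in the same event. This is chosen because the axial C9 substituent cannot be obtained by equilibration or by addition of hydrogen from the open face.

**13 ⇒ 11 ⇒ 10.** The 7α-hydroxy C8=C9 pattern of 13 is the Wharton product of the 7α,8α-epoxy-9-ketone 11, which comes from enone 10 by nucleophilic epoxidation anti to the C10 methyl group. The C9 oxygen of the quinone is thereby moved to C7 and C9 becomes the CH that later receives C11.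

**10 ⇒ 7.** H5 is disconnected: the trans-fused enone 10 is traced to the linear dienone 7 by reductive addition of hydrogen at C5. Base equilibration of the cis adduct 4 is not relied on. In the trans isomer of 4 the C4 methyl groups flank the C6 carbonyl oxygen and oppose the C10 methyl group, whereas the cis isomer can place C4 axially on the nearly flat ene-dione ring, where nothing opposes it. The equilibrium may therefore lie on the cis side. A kinetically controlled protonation at C5 under stereoelectronic control is the safer way to the trans fusion.

**7 ⇒ 6 ⇒ 4.** The C6 oxygen is removed through the enol triflate 6. H5 is the only α-hydrogen of 4, so its acidity is used to make C5 trigonal and to turn the C6 carbonyl into a leaving group in one step. Reduction of the C6–O bond then gives 7.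

**4 ⇒ 2 + 3.** Ring A is cut at C1–C10 and C4–C5, the two bonds of a [4+2] cycloaddition between diene 2 and the C5=C10 alkene of quinone 3. This one step brings in C1–C4, the C3 oxygen, the gem-dimethyl group and the quaternary C10 under catalyst control. The forward reaction has to choose one of the two mirror-related quinone alkenes, one face, and the orientation that avoids joining C4 to C10.

**2 ⇒ 1.** Diene 2 is the silyl enol ether of 4-methylpent-1-en-3-one 1, which can enolise only towards the isopropyl carbon.

## Alternatives that were turned down

**Alternative 1: angular methyl from a hydroxyl-directed cyclopropane.** The C10 methyl group is traced to the methylene of a cyclopropane spanning C9 and C10.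
- Forward key step: Simmons–Smith cyclopropanation (Et2Zn, CH2I2) of the C9=C10 alkene of the 8β-allylic alcohol A2, delivered on the hydroxyl face, to give A1. Oxidation at C8 and reductive cleavage of the C9–CH2 bond would then reveal the methyl group.
- For: directed cyclopropanation is very dependable and its facial control is complete. On reliability of the key step it is stronger than the chosen cycloaddition.
- Against: A2, with C5 and the C8 carbinol already defined, needs an enantioselective synthesis of its own. After ring opening only C5 and C10 are in place. The C8 methyl group, the C7=C8 alkene and the axial C9–C11 bond must all still be built from a C8 carbonyl, next to which C9 is epimerisable towards the wrong, equatorial side.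
- Comparison: the route is longer and linear. The chosen strategy sets C10 by the catalyst in the ring-forming step, brings the C8 methyl group and the C7=C8 unsaturation with the quinone, and fixes C9 by a sigmatropic relay that never passes through an epimerisable centre.

**Alternative 2: ring B by cycloaddition onto a ring A diene.** Ring B is cut at C9–C10 and C7–C8.
- Forward key step: the ethoxy diene A4 (C10=C5–C6(OEt)=C7) adds the N-crotonoyl oxazolidinone A5, activated by Cu(OTf)2 and a chiral tert-butyl bis(oxazoline), in the endo mode to give A3.
- For: A3 already holds C11 (as the acyl carbon) on C9 anti to the C10 methyl group, together with the C8 methyl group and the quaternary C10. On C9 this is stronger than the chosen route, which spends four steps there.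
- Against: the C10 terminus of A4 is a fully substituted ring carbon, its s-cis conformer is crowded by the C4 methyl groups, and β-substituted acyl oxazolidinones are the slow dienophiles for this catalyst class. A3 then carries an enol ether at C5=C6: the C6 oxygen has to be deleted, H5 set trans, and the C7=C8 alkene introduced at a position that has no activating group once C6 is deoxygenated. The C8 stereocentre is made only to be destroyed.
- Comparison: the chosen cycloaddition uses a far more reactive dienophile, and the quinone supplies the C7=C8 unsaturation in the right place.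

**Alternative 3: ring B by ring-closing metathesis.** The C7=C8 alkene is cut.
- Forward key step: the second-generation Grubbs catalyst joins the C5 allyl group and the C9 isopropenyl group of A7, with loss of ethylene, to give the bicyclic ester A6.
- For: closure of a six-membered trisubstituted alkene is among the most predictable ring closures, leaves no oxygen to remove at C6 and poses no regiochemical question. On predictability it is stronger than the chosen key step.
- Against: C5, C9 and the quaternary C10 must all be set on A7 beforehand, so the stereochemical problem is moved and not solved. H9 of A6 is both α to the ester and allylic, and the required axial ester is the less stable epimer, so base can epimerise it or pull the alkene into conjugation. Ring A still needs saturation of C1=C2 beside C7=C8 and adjustment at C3.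
- Comparison: the chosen strategy is convergent, creates the quaternary centre in the bond-forming step, and is several steps shorter.

Key step: step 2

## Assumptions

- The sense of induction in step 2 is assigned from the accepted pre-transition-state model of the protonated oxazaborolidine (quinone bound at the C6 oxygen on the side of H5, C5=C10 stacked on the neighbouring phenyl group). On that model the catalyst from (S)-diphenylprolinol leads to the 10R series; the mirror-image catalyst would be used if the sense proved opposite.
- 4-Methylpent-1-en-3-one 1 is taken as purchasable in stabilised form.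

## Route

Step 1
Reactants: 1 4-methylpent-1-en-3-one
Product: 2 4-methyl-3-(triisopropylsilyloxy)penta-1,3-diene
Conditions: iPr3SiOTf, Et3N, CH2Cl2, 0 °C → rt
Reagents that add atoms: triisopropylsilyl trifluoromethanesulfonate, CC(C)[Si](OS(=O)(=O)C(F)(F)F)(C(C)C)C(C)C
Why: Soft enolisation (enol silylation): the silyl triflate activates the carbonyl oxygen and Et3N removes the isopropyl methine proton, the only enolisable hydrogen of 1, so a single cross-conjugated silyl enol ether should result; no stereocentre is formed.

Step 2
Reactants: 2 4-methyl-3-(triisopropylsilyloxy)penta-1,3-diene; 3 2,6-dimethyl-1,4-benzoquinone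
Product: 4 (5S,10R)-3-(triisopropylsilyloxy)-11-nordrima-2,7-diene-6,9-dione (cis-fused, H5 and the C10 methyl group both β)
Conditions: (S)-3,3-diphenyl-1-(o-tolyl)hexahydropyrrolo[1,2-c][1,3,2]oxazaborol-7-ium bis(trifluoromethylsulfonyl)imide (20 mol %, from the B-o-tolyl oxazaborolidine of (S)-diphenylprolinol and HNTf2), CH2Cl2, −78 → −20 °C
Reagents that add atoms: none
Why: The protonated oxazaborolidine binds the C6 carbonyl oxygen of 3 on the lone pair beside H5, so that the C5=C10 alkene lies over a phenyl group of the catalyst and 2 adds to the open face in a concerted, asynchronous, normal-demand [4+2] cycloaddition; the closest known reaction type is the oxazaborolidinium-catalysed addition of 2-silyloxy dienes to substituted benzoquinones. Ring A is closed by this cycloaddition as a six-membered ring, C1–C10 and C4–C5 forming suprafacially on both partners. C10 is fixed by the catalyst, which selects one of the two mirror-related quinone alkenes and one of its faces; C5 follows from suprafacial addition and is therefore cis to the C10 methyl group (it is erased in step 3 and set again in step 5). The step needs regioselectivity: the other orientation would join the fully substituted C4 terminus to the methyl-bearing C10 and is shut out by that clash, while in the wanted orientation the unhindered CH2 terminus leads bond formation at C10, the β-carbon of the catalyst-bound enone, and the charge that develops at C4 is carried by its two methyl groups. The silyloxy group by itself polarises the diene towards C4, which matches C5 only in the uncomplexed quinone, where the C9 carbonyl is the stronger acceptor; under the Lewis acid the orientation therefore rests on sterics and on the gem-dimethyl group. The Z-methyl group of 2 disfavours the s-cis conformer, so the reaction should be slower than with unsubstituted silyloxy dienes and is run warmer.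

Step 3
Reactants: 4 (5S,10R)-3-(triisopropylsilyloxy)-11-nordrima-2,7-diene-6,9-dione
Product: 6 (10R)-9-oxo-3-(triisopropylsilyloxy)-11-nordrima-2,5,7-trien-6-yl trifluoromethanesulfonate, via potassium dienolate 5 (not isolated)
Conditions: KN(SiMe3)2, THF, −78 °C; then 2-[N,N-bis(trifluoromethylsulfonyl)amino]-5-chloropyridine, −78 °C
Reagents that add atoms: 2-[N,N-bis(trifluoromethylsulfonyl)amino]-5-chloropyridine, O=S(=O)(N(c1ccc(Cl)cn1)S(=O)(=O)C(F)(F)F)C(F)(F)F
Why: Kinetic enolate O-sulfonylation (enol triflate formation): H5 is the only α-hydrogen of either carbonyl because C10 is quaternary and C8 is trigonal, the amide base at −78 °C should take it in preference to the vinylogous C8-methyl protons, and the enolate cannot aromatise; the C5 stereocentre of 4 is erased on purpose.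

Step 4
Reactants: 6 (10R)-9-oxo-3-(triisopropylsilyloxy)-11-nordrima-2,5,7-trien-6-yl trifluoromethanesulfonate
Product: 7 (10R)-3-(triisopropylsilyloxy)-11-nordrima-2,5,7-trien-9-one
Conditions: Pd(OAc)2 (5 mol %), PPh3, Bu3N, HCO2H, DMF, 60 °C
Reagents that add atoms: none
Why: Palladium-catalysed formate reduction of an enol triflate: oxidative addition of the C6–O bond to zerovalent palladium, exchange of triflate for formate, loss of CO2 and reductive elimination of C6–H; the dienone has no enolisable hydrogen and is inert to the amine.

Step 5
Reactants: 7 (10R)-3-(triisopropylsilyloxy)-11-nordrima-2,5,7-trien-9-one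
Product: 10 (5R,10R)-3-(triisopropylsilyloxy)-11-nordrima-2,7-dien-9-one (trans-fused, H5 α), via lithium dienolate 8 (not isolated), via deconjugated ketone 9 (not isolated)
Conditions: Li, NH3(l)/THF, t-BuOH (1 equiv), −78 °C; NH4Cl; then DBU (cat.), CH2Cl2, rt
Reagents that add atoms: none
Why: Dissolving-metal 1,6-reduction of a linearly conjugated dienone: the dianion is protonated at its terminus C5 with the new C–H bond perpendicular to the remaining dienolate, and of the two half-chair arrangements that allow this overlap the one with C1 and C4 both equatorial on ring B is lower, so H5 should become α (trans fusion) under kinetic control, as in the reduction of octalones to trans-decalones. Work-up protonates dienolate 8 at C8 to give 9, and the amidine base then moves the alkene into conjugation through the same dienolate without touching C5.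

Step 6
Reactants: 10 (5R,10R)-3-(triisopropylsilyloxy)-11-nordrima-2,7-dien-9-one
Product: 11 7α,8α-epoxy-3-(triisopropylsilyloxy)-11-nordrim-2-en-9-one (H5 α)
Conditions: t-BuOOH, BnNMe3OH (cat.), THF, 0 °C → rt
Reagents that add atoms: tert-butyl hydroperoxide, CC(C)(C)OO
Why: Weitz–Scheffer nucleophilic epoxidation: the peroxide anion adds to C7 along the axial trajectory on the α-face, away from the C10 methyl group, and the enolate closes the oxirane on the same face, setting C7 and C8; the electron-rich silyl enol ether is not attacked by a nucleophilic oxidant.

Step 7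
Reactants: 11 7α,8α-epoxy-3-(triisopropylsilyloxy)-11-nordrim-2-en-9-one
Product: 13 3-(triisopropylsilyloxy)-11-nordrima-2,8-dien-7α-ol (H5 α), via epoxy hydrazone 12 (not isolated)
Conditions: N2H4·H2O, AcOH (cat.), MeOH, 0 °C → rt
Reagents that add atoms: none
Why: Wharton transposition: the hydrazone of the epoxy ketone opens the C8–O bond, and loss of N2 from the alkenyl diazene leaves C9 as the CH of a C8=C9 alkene; the C7–O bond is not broken, so the hydroxyl group stays α.

Step 8
Reactants: 13 3-(triisopropylsilyloxy)-11-nordrima-2,8-dien-7α-ol
Product: 14 7α-[(tributylstannyl)methoxy]-3-(triisopropylsilyloxy)-11-nordrima-2,8-diene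
Conditions: KH, Bu3SnCH2I, THF, 0 °C → rt
Reagents that add atoms: tributyl(iodomethyl)stannane, CCCC[Sn](CCCC)(CCCC)CI
Why: Williamson etherification of the potassium alkoxide with a primary iodide; no stereocentre is affected.

Step 9
Reactants: 14 7α-[(tributylstannyl)methoxy]-3-(triisopropylsilyloxy)-11-nordrima-2,8-diene
Product: 16 (5S,9S,10R)-3-(triisopropylsilyloxy)drima-2,7-dien-11-ol (H9 β, CH2OH α), via lithiomethyl ether 15 (not isolated)
Conditions: n-BuLi, THF, −78 → −20 °C; H2O
Reagents that add atoms: none
Why: Still–Wittig rearrangement: tin–lithium exchange gives the α-alkoxy carbanion 15, whose suprafacial [2,3]-sigmatropic shift forms C9–C11 on the face of the pseudo-axial C7–O bond (α) while the alkene moves to C7=C8, so C9 is set with C11 anti to the C10 methyl group.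

Step 10
Reactants: 16 (5S,9S,10R)-3-(triisopropylsilyloxy)drima-2,7-dien-11-ol; 17 umbelliferone (7-hydroxycoumarin)
Product: 18 7-{[(5S,9S,10R)-3-(triisopropylsilyloxy)drima-2,7-dien-11-yl]oxy}coumarin
Conditions: PPh3, DIAD, THF, 0 → 40 °C
Reagents that add atoms: none
Why: Mitsunobu etherification: the acidic phenol of 17 displaces the oxyphosphonium derivative of the primary C11 carbinol by SN2; no stereocentre is involved and the lactone is not exposed to base.

Step 11
Reactants: 18 7-{[(5S,9S,10R)-3-(triisopropylsilyloxy)drima-2,7-dien-11-yl]oxy}coumarin
Product: 19 7-{[(5S,9S,10R)-3-oxodrim-7-en-11-yl]oxy}coumarin, i.e. 7-{[(1S,4aS,8aR)-2,5,5,8a-tetramethyl-6-oxo-1,4,4a,5,6,7,8,8a-octahydronaphthalen-1-yl]methoxy}-2H-chromen-2-one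
Conditions: Bu4NF, AcOH, THF, 0 °C → rt
Reagents that add atoms: none
Why: Fluoride cleavage of the silyl enol ether, buffered with acetic acid, protonates C2 and returns the C3 ketone without opening the lactone or moving the C7=C8 alkene.

## Compound list

1 | 4-methylpent-1-en-3-one | C=CC(=O)C(C)C | starting material
2 | 4-methyl-3-(triisopropylsilyloxy)penta-1,3-diene | C=CC(O[Si](C(C)C)(C(C)C)C(C)C)=C(C)C | intermediate
3 | 2,6-dimethyl-1,4-benzoquinone | CC1=CC(=O)C=C(C)C1=O | starting material
4 | (5S,10R)-3-(triisopropylsilyloxy)-11-nordrima-2,7-diene-6,9-dione, cis-fused | CC1=CC(=O)[C@H]2C(C)(C)C(O[Si](C(C)C)(C(C)C)C(C)C)=CC[C@@]2(C)C1=O | intermediate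
5 | potassium (10R)-9-oxo-3-(triisopropylsilyloxy)-11-nordrima-2,5,7-trien-6-olate (not isolated) | CC1=CC([O-])=C2C(C)(C)C(O[Si](C(C)C)(C(C)C)C(C)C)=CC[C@@]2(C)C1=O.[K+] | intermediate
6 | (10R)-9-oxo-3-(triisopropylsilyloxy)-11-nordrima-2,5,7-trien-6-yl trifluoromethanesulfonate | CC1=CC(OS(=O)(=O)C(F)(F)F)=C2C(C)(C)C(O[Si](C(C)C)(C(C)C)C(C)C)=CC[C@@]2(C)C1=O | intermediate
7 | (10R)-3-(triisopropylsilyloxy)-11-nordrima-2,5,7-trien-9-one | CC1=CC=C2C(C)(C)C(O[Si](C(C)C)(C(C)C)C(C)C)=CC[C@@]2(C)C1=O | intermediate
8 | lithium 3-(triisopropylsilyloxy)-11-nordrima-2,6,8-trien-9-olate, H5 α (not isolated) | CC=1C=C[C@@H]2C(C)(C)C(O[Si](C(C)C)(C(C)C)C(C)C)=CC[C@@]2(C)C=1[O-].[Li+] | intermediate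
9 | 3-(triisopropylsilyloxy)-11-nordrima-2,6-dien-9-one, H5 α, C8 epimers (not isolated) | CC1C=C[C@@H]2C(C)(C)C(O[Si](C(C)C)(C(C)C)C(C)C)=CC[C@@]2(C)C1=O | intermediate
10 | (5R,10R)-3-(triisopropylsilyloxy)-11-nordrima-2,7-dien-9-one, trans-fused | CC1=CC[C@@H]2C(C)(C)C(O[Si](C(C)C)(C(C)C)C(C)C)=CC[C@@]2(C)C1=O | intermediate
11 | 7α,8α-epoxy-3-(triisopropylsilyloxy)-11-nordrim-2-en-9-one, H5 α | C[C@]12O[C@H]1C[C@@H]3C(C)(C)C(O[Si](C(C)C)(C(C)C)C(C)C)=CC[C@@]3(C)C2=O | intermediate
12 | hydrazone of 11 at C9 (not isolated) | C[C@]12O[C@H]1C[C@@H]3C(C)(C)C(O[Si](C(C)C)(C(C)C)C(C)C)=CC[C@@]3(C)C2=NN | intermediate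
13 | 3-(triisopropylsilyloxy)-11-nordrima-2,8-dien-7α-ol, H5 α | CC=1[C@@H](O)C[C@@H]2C(C)(C)C(O[Si](C(C)C)(C(C)C)C(C)C)=CC[C@@]2(C)C=1 | intermediate
14 | 7α-[(tributylstannyl)methoxy]-3-(triisopropylsilyloxy)-11-nordrima-2,8-diene | CC=1[C@@H](OC[Sn](CCCC)(CCCC)CCCC)C[C@@H]2C(C)(C)C(O[Si](C(C)C)(C(C)C)C(C)C)=CC[C@@]2(C)C=1 | intermediate
15 | 7α-(lithiomethoxy)-3-(triisopropylsilyloxy)-11-nordrima-2,8-diene (not isolated) | CC=1[C@@H](OC[Li])C[C@@H]2C(C)(C)C(O[Si](C(C)C)(C(C)C)C(C)C)=CC[C@@]2(C)C=1 | intermediate
16 | (5S,9S,10R)-3-(triisopropylsilyloxy)drima-2,7-dien-11-ol | CC1=CC[C@@H]2C(C)(C)C(O[Si](C(C)C)(C(C)C)C(C)C)=CC[C@@]2(C)[C@H]1CO | intermediate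
17 | umbelliferone (7-hydroxycoumarin) | O=c1ccc2ccc(O)cc2o1 | starting material
18 | 7-{[(5S,9S,10R)-3-(triisopropylsilyloxy)drima-2,7-dien-11-yl]oxy}coumarin | CC1=CC[C@@H]2C(C)(C)C(O[Si](C(C)C)(C(C)C)C(C)C)=CC[C@@]2(C)[C@H]1COc1ccc2ccc(=O)oc2c1 | intermediate
19 | 7-{[(5S,9S,10R)-3-oxodrim-7-en-11-yl]oxy}coumarin | CC1=CC[C@@H]2C(C)(C)C(=O)CC[C@@]2(C)[C@H]1COc1ccc2ccc(=O)oc2c1 | target

## Step count and weak points

Total: 11 steps. Longest linear sequence: 11 steps (1 → 19); 3 and 17 enter directly.

**Step 2 (key step).** The most likely failure is slow cycloaddition. The hindered, poorly polarised diene may then be consumed by conjugate addition to the activated quinone followed by silyl transfer and aromatisation, or by protodesilylation. Face selectivity may also erode at the higher temperature needed.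
Fallback: starting from 2 and 3, the cycloaddition is run without any catalyst under high pressure (about 12 kbar, CH2Cl2, rt). The free quinone's own polarisation (C9 carbonyl as the stronger acceptor) then matches the silyloxy-activated C4 terminus, and no acid is present to attack the enol ether. This gives racemic material, from which the mirror image of 4, ent-4 F1, is removed by preparative chromatography on a chiral stationary phase. The route is rejoined at 4.

**Step 3.** Deprotonation of the hindered H5 may be slow, so that the base removes a C8-methyl proton instead and the extended enolate is triflated.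
Fallback: starting from 4, NaBH4 with CeCl3·7H2O (MeOH, −78 °C) should reduce the less hindered C6 carbonyl to the C6 allylic alcohol F2. Dehydration across C5–C6 with Martin sulfurane, Ph2S[OC(CF3)2Ph]2, then gives the dienone. The route is rejoined at 7 without any enolate.

**Step 5.** Protonation of the dianion may occur at C7 instead of C5, leaving an isolated C5=C6 alkene, or on the β-face of C5, giving the cis fusion; over-reduction of the carbonyl is a lesser risk.
Fallback: starting from 7, both ring-B alkenes are hydrogenated (H2, 4 atm, Pd on carbon, EtOAc) from the α-face, the known preference of 4,4,10-trimethyl-Δ5-octalins, to give the saturated trans ketone F3. LiN(iPr)2 and Me3SiCl convert it into the C8=C9 trimethylsilyl enol ether F4, and Pd(OAc)2 in MeCN (Saegusa–Ito dehydrogenation) restores the C7=C8 enone; the far more hindered ring-A enol ether should be left. The route is rejoined at 10.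

**Step 7.** The C9 ketone lies between a quaternary carbon and a fully substituted oxirane carbon, so hydrazone formation may be slow and hydrazine or methanol may open the epoxide first.
Fallback: starting from 11, NaBH4 with CeCl3·7H2O gives the C9 epoxy alcohol F5, and NaH, CS2 and MeI give its S-methyl xanthate F6. Bu3SnH with AIBN (PhH, 80 °C) generates the C9 radical, which opens the C8–O bond; the C7 alkoxy radical takes hydrogen from the stannane. The route is rejoined at 13.

**Step 10.** SN2 at the β-branched, homoallylic C11 may be slow, so that the oxyphosphonium salt is diverted to N-alkylation of the reduced azodicarboxylate or to elimination towards C9.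
Fallback: starting from 16, the aryl–oxygen bond is made instead by palladium-catalysed O-arylation with purchased 7-bromocoumarin F7 ([(allyl)PdCl]2, RockPhos, Cs2CO3, PhMe, 90 °C). No substitution at C11 is then needed. The route is rejoined at 18.

## Further compounds

F1 | step 2 | ent-4, (5R,10S)-3-(triisopropylsilyloxy)-11-nordrima-2,7-diene-6,9-dione | CC1=CC(=O)[C@@H]2C(C)(C)C(O[Si](C(C)C)(C(C)C)C(C)C)=CC[C@]2(C)C1=O
F2 | step 3 | 6-hydroxy-3-(triisopropylsilyloxy)-11-nordrima-2,7-dien-9-one, cis-fused, C6 configuration open | CC1=CC(O)[C@H]2C(C)(C)C(O[Si](C(C)C)(C(C)C)C(C)C)=CC[C@@]2(C)C1=O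
F3 | step 5 | 3-(triisopropylsilyloxy)-11-nordrim-2-en-9-one, trans-fused, C8 epimers | CC1CC[C@@H]2C(C)(C)C(O[Si](C(C)C)(C(C)C)C(C)C)=CC[C@@]2(C)C1=O
F4 | step 5 | 3-(triisopropylsilyloxy)-9-(trimethylsilyloxy)-11-nordrima-2,8-diene, H5 α | CC=1CC[C@@H]2C(C)(C)C(O[Si](C(C)C)(C(C)C)C(C)C)=CC[C@@]2(C)C=1O[Si](C)(C)C
F5 | step 7 | 7α,8α-epoxy-3-(triisopropylsilyloxy)-11-nordrim-2-en-9-ol, C9 configuration open | C[C@]12O[C@H]1C[C@@H]3C(C)(C)C(O[Si](C(C)C)(C(C)C)C(C)C)=CC[C@@]3(C)C2O
F6 | step 7 | O-[7α,8α-epoxy-3-(triisopropylsilyloxy)-11-nordrim-2-en-9-yl] S-methyl carbonodithioate | C[C@]12O[C@H]1C[C@@H]3C(C)(C)C(O[Si](C(C)C)(C(C)C)C(C)C)=CC[C@@]3(C)C2OC(=S)SC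
F7 | step 10 | 7-bromocoumarin (purchased reagent of the fallback) | O=c1ccc2ccc(Br)cc2o1
A1 | alternative 1 | 9,10-methano 8β-alcohol with the cyclopropane on the β-face, C3 ethylene ketal | O[C@@H]1CC[C@@H]2C(C)(C)C3(OCCO3)CC[C@]24C[C@H]14
A2 | alternative 1 | 8β-allylic alcohol with C9=C10 alkene, C3 ethylene ketal | O[C@@H]1CC[C@@H]2C(C)(C)C3(OCCO3)CCC2=C1
A3 | alternative 2 | endo adduct with C5=C6 enol ether and C9 acyl group anti to the C10 methyl group | C[C@@H]1CC(OCC)=C2C(C)(C)C3(OCCO3)CC[C@@]2(C)[C@H]1C(=O)N1CCOC1=O
A4 | alternative 2 | 7-(1-ethoxyethenyl)-6,6,8-trimethyl-1,4-dioxaspiro[4.5]dec-7-ene | C=C(OCC)C1=C(C)CCC2(OCCO2)C1(C)C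
A5 | alternative 2 | (E)-3-(but-2-enoyl)oxazolidin-2-one | C/C=C/C(=O)N1CCOC1=O
A6 | alternative 3 | bicyclic C11 methyl ester with C7=C8 and C1=C2 alkenes and C3 silyl ether | CC1=CC[C@@H]2C(C)(C)[C@H](O[Si](C)(C)C(C)(C)C)C=C[C@@]2(C)[C@H]1C(=O)OC
A7 | alternative 3 | ring A diene with C5 allyl and C9 isopropenyl groups | C=CC[C@@H]1C(C)(C)[C@H](O[Si](C)(C)C(C)(C)C)C=C[C@@]1(C)[C@H](C(C)=C)C(=O)OC
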